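The cyclohexene ring is disconnected at C5–C6 (shikimate numbering: C1 carries CO2Me, C1=C2, oxygens on C3, C4 and C5, C6 is CH2). The key step exploits the fact that the oxygen-bearing C5 is linked through the C6 methylene to C1 of the enoate. A C5 α-silyloxy radical, released by cathodic decarboxylation, closes the carbocycle onto an acrylate CH2, and loss of acetate from C2 installs C1=C2, so ring, alkene and the C5 stereocentre arise in one operation. The precursor is the N-hydroxyphthalimide ester of a D-mannose-derived α-silyloxy acid carrying the cis-3,4-acetonide and a Baylis–Hillman acetate; the acetate and both 2-methylbutanoates are installed last.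

Key step: step 9

Remark: the target is read as methyl (3R,4S,5R)-3-O-acetyl-4,5-bis-O-[(2R)-2-methylbutanoyl]shikimate (natural shikimate configuration); shikimate numbers are used for the future ring atoms in open-chain intermediates too, and C2/C3 of D-mannose supply C3/C4.

Step 1
Reactants: 1 diacetone-D-mannose (2,3:5,6-di-O-isopropylidene-α-D-mannofuranose)
Product: 2 heptenitol with one free hydroxyl (1,2-dideoxy-3,4:6,7-di-O-isopropylidene-D-manno-hept-1-enitol, free 5-OH)
Conditions: Ph3PCH3Br, KOtBu, THF, 0 °C to reflux
Reagents that add atoms: methyltriphenylphosphonium bromide, C[P+](c1ccccc1)(c1ccccc1)c1ccccc1.[Br-]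
Why: Wittig methylenation of the open-chain aldehyde in equilibrium with the lactol frees the former ring oxygen (future O5) as the only hydroxyl and installs a vinyl group as the masked C2 aldehyde; no stereocentre is formed or touched.

Step 2
Reactants: 2 heptenitol with free 5-OH
Product: 3 silyl ether of 2 (5-O-(tert-butyldimethylsilyl)-1,2-dideoxy-3,4:6,7-di-O-isopropylidene-D-manno-hept-1-enitol)
Conditions: TBSOTf, 2,6-lutidine, CH2Cl2, 0 °C
Reagents that add atoms: tert-butyldimethylsilyl trifluoromethanesulfonate, CC(C)(C)[Si](C)(C)OS(=O)(=O)C(F)(F)F
Why: Silyl triflate silylation under buffered conditions protects the hindered secondary alcohol flanked by two dioxolanes and provides the oxygen substituent that will later stabilise the C5 radical; both acetonides tolerate it.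

Step 3
Reactants: 3 silyl ether of 2
Product: 5 aldehydo-D-mannose derivative (4-O-(tert-butyldimethylsilyl)-2,3:5,6-di-O-isopropylidene-aldehydo-D-mannose), via secondary ozonide 4 (not isolated)
Conditions: O3, CH2Cl2, −78 °C; then PPh3, −78 °C to rt
Reagents that add atoms: ozone, [O-][O+]=O
Why: Ozonolysis with reductive work-up (Criegee mechanism) cleaves the only alkene to the α-alkoxy aldehyde at C2 before any acrylate is in the molecule, so no alkene chemoselectivity is needed; the dioxolane stereocentres are untouched.

Step 4
Reactants: 5 aldehydo-D-mannose derivative; 6 methyl acrylate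
Product: 7 Baylis–Hillman alcohol (methyl 6-O-(tert-butyldimethylsilyl)-2-deoxy-4,5:7,8-di-O-isopropylidene-2-methylideneoctonate, D-manno at C4–C7, both epimers at the new carbinol C3 of the octonate, which is ring C2)
Conditions: DABCO (1 equiv), methyl acrylate (5 equiv), 1,4-dioxane/H2O (1:1), rt
Reagents that add atoms: none
Why: Morita–Baylis–Hillman reaction, in which the DABCO–acrylate zwitterion adds to the activated α-alkoxy aldehyde; the new carbinol centre forms unselectively, which is acceptable because it is destroyed when acetate leaves in step 9.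

Step 5
Reactants: 7 Baylis–Hillman alcohol
Product: 8 Baylis–Hillman acetate (acetate of 7 at the carbinol, both epimers)
Conditions: Ac2O, pyridine, DMAP (5 mol %), CH2Cl2, 0 °C
Reagents that add atoms: acetic anhydride, CC(=O)OC(C)=O
Why: DMAP-catalysed acetylation turns the allylic hydroxyl into the leaving group needed for the later elimination, and is run cold and briefly so that the acetate does not undergo allylic transposition.

Step 6
Reactants: 8 Baylis–Hillman acetate
Product: 10 α-silyloxy aldehyde (CHO on the carbon bearing OTBS, one carbon shorter than 8; internal cis-acetonide, allylic acetate and acrylate retained), via terminal diol 9 (not isolated)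
Conditions: H5IO6, EtOAc, 0 °C to rt
Reagents that add atoms: none
Why: One-pot acetal hydrolysis and glycol cleavage with periodic acid (Malaprade-type) is selective for the terminal acetonide over the internal cis-dioxolane and unmasks the carboxyl carbon only now, so no free acid is carried through steps 4 and 5; the centre α to the new aldehyde (future C5) is planarised later, so its integrity is not critical.

Step 7
Reactants: 10 α-silyloxy aldehyde
Product: 11 α-silyloxy carboxylic acid
Conditions: NaClO2, NaH2PO4, 2-methyl-2-butene, t-BuOH/H2O, 0 °C to rt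
Reagents that add atoms: sodium chlorite, [Na+].[O-]Cl=O
Why: Pinnick oxidation converts the aldehyde into the acid under buffered conditions that spare silyl ether, acetonide, allylic acetate and enoate, with 2-methyl-2-butene scavenging HOCl.

Step 8
Reactants: 11 α-silyloxy carboxylic acid; 12 N-hydroxyphthalimide
Product: 13 redox-active ester (N-phthalimidoyl ester of 11; in ring numbering C5 bears OTBS and the activated carboxyl, C3/C4 sit in the cis-dioxolane, C2 bears OAc, C1 bears CO2Me and the C6 methylidene)
Conditions: DIC, DMAP (5 mol %), CH2Cl2, 0 °C to rt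
Reagents that add atoms: none
Why: Carbodiimide (Steglich-type) coupling of the acid with N-hydroxyphthalimide gives the N-acyloxyphthalimide without touching any stereocentre.

Step 9
Reactants: 13 redox-active ester
Product: 15 methyl 5-O-(tert-butyldimethylsilyl)-3,4-O-isopropylideneshikimate, via ester enolate 14 (not isolated)
Conditions: undivided cell, graphite-felt cathode, Zn anode, n-Bu4NPF6 (0.1 M), DMA, 5 mM in 13, constant current (about 2.2 F/mol), rt, Ar; aq. NH4Cl work-up
Reagents that add atoms: none
Why: Proposed new method: one-electron reduction of the N-acyloxyphthalimide at the cathode gives a radical anion that fragments to phthalimide anion, CO2 and the nucleophilic C5 α-silyloxy radical, which adds to the polarity-matched CH2 terminus (C6) of the acrylate; the tertiary α-ester radical at C1 is then reduced at the same electrode to the enolate 14, which expels the C2 acetate (E1cB) to give C1=C2, while oxidation of the Zn anode balances the charge. The closest known reaction types are the intermolecular electroreductive decarboxylative Giese addition of N-hydroxyphthalimide esters and radical addition–elimination on Baylis–Hillman acetates; the intramolecular ring-forming combination has no direct precedent. The single ring closes in the 6-endo-trig mode, the 5-exo path being disfavoured because it would require attack at the fully substituted, electron-poor C1. The new C5 stereocentre is set in the C5–C6 bond formation under substrate control by the cis-fused 3,4-dioxolane: a chair-like transition state with the bulky silyloxy group pseudo-equatorial, i.e. trans to O4, is expected but not secured. The step needs chemoselective reduction of the redox-active ester in the presence of the enoate, secured by its much less negative reduction potential, and ring closure in competition with intermolecular addition or premature reduction of the C5 radical, secured by high dilution, the cis disposition of the two arms on the dioxolane and the reluctance of an α-oxy radical to accept an electron. The configurations at C2 and C5 of 13 are irrelevant because both centres are planarised.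

Step 10
Reactants: 15 methyl 5-O-(tert-butyldimethylsilyl)-3,4-O-isopropylideneshikimate
Product: 16 methyl shikimate (methyl (3R,4S,5R)-3,4,5-trihydroxycyclohex-1-ene-1-carboxylate)
Conditions: TFA/H2O (4:1), 0 °C to rt
Reagents that add atoms: none
Why: Acid-catalysed hydrolysis removes the isopropylidene acetal and the silyl ether together and leads to a known triol, so the C5 configuration from step 9 can be checked against authentic material; no stereocentre is affected.

Step 11
Reactants: 16 methyl shikimate
Product: 18 methyl 3-O-acetylshikimate, via cyclic orthoacetate 17 (not isolated)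
Conditions: MeC(OMe)3 (1.3 equiv), CSA (cat.), MeCN, rt; then AcOH/H2O (4:1), rt
Reagents that add atoms: trimethyl orthoacetate, CC(OC)(OC)OC; water, O
Why: Orthoester route to a monoester of a cis-diol: the cis-3,4-diol forms the five-membered cyclic orthoacetate in preference to the trans-4,5-diol, and mild acid hydrolysis opens it to the ester on the pseudo-axial O3 and the free equatorial O4 hydroxyl, as in the well-known axial monoacetylation of pyranoside cis-diols.

Step 12
Reactants: 18 methyl 3-O-acetylshikimate; 19 (R)-2-methylbutanoic acid
Product: 20 methyl 3-O-acetyl-4,5-bis-O-[(2R)-2-methylbutanoyl]shikimate (target)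
Conditions: 19 (3 equiv), DIC, DMAP, CH2Cl2, 0 °C to rt
Reagents that add atoms: none
Why: Steglich esterification puts the same acyl group on both remaining hydroxyls, so O4 and O5 need no differentiation; acylation at low temperature should outrun acetyl migration from O3, and the α-stereocentre of the simple alkyl-branched acid is not prone to enolisation under these conditions.

Compound list
1 | 2,3:5,6-di-O-isopropylidene-α-D-mannofuranose | O[C@H]1O[C@H]([C@H]2COC(C)(C)O2)[C@@H]2OC(C)(C)O[C@H]12 | starting material
2 | 1,2-dideoxy-3,4:6,7-di-O-isopropylidene-D-manno-hept-1-enitol | C=C[C@H]1OC(C)(C)O[C@H]1[C@H](O)[C@H]1COC(C)(C)O1 | intermediate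
3 | 5-O-(tert-butyldimethylsilyl)-1,2-dideoxy-3,4:6,7-di-O-isopropylidene-D-manno-hept-1-enitol | C=C[C@H]1OC(C)(C)O[C@H]1[C@H](O[Si](C)(C)C(C)(C)C)[C@H]1COC(C)(C)O1 | intermediate
4 | secondary ozonide (1,2,4-trioxolane) of 3, mixture at the trioxolane carbon | C1OC(OO1)[C@H]1OC(C)(C)O[C@H]1[C@H](O[Si](C)(C)C(C)(C)C)[C@H]1COC(C)(C)O1 | intermediate
5 | 4-O-(tert-butyldimethylsilyl)-2,3:5,6-di-O-isopropylidene-aldehydo-D-mannose | O=C[C@H]1OC(C)(C)O[C@H]1[C@H](O[Si](C)(C)C(C)(C)C)[C@H]1COC(C)(C)O1 | intermediate
6 | methyl acrylate | C=CC(=O)OC | starting material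
7 | Baylis–Hillman alcohol: methyl 6-O-(tert-butyldimethylsilyl)-2-deoxy-4,5:7,8-di-O-isopropylidene-2-methylideneoctonate, D-manno at C4–C7, both C3 epimers | COC(=O)C(=C)C(O)[C@H]1OC(C)(C)O[C@H]1[C@H](O[Si](C)(C)C(C)(C)C)[C@H]1COC(C)(C)O1 | intermediate
8 | Baylis–Hillman acetate: 3-O-acetate of 7, both C3 epimers | COC(=O)C(=C)C(OC(C)=O)[C@H]1OC(C)(C)O[C@H]1[C@H](O[Si](C)(C)C(C)(C)C)[C@H]1COC(C)(C)O1 | intermediate
9 | terminal 7,8-diol of 8 | COC(=O)C(=C)C(OC(C)=O)[C@H]1OC(C)(C)O[C@H]1[C@H](O[Si](C)(C)C(C)(C)C)[C@H](O)CO | intermediate
10 | α-silyloxy aldehyde: methyl 3-O-acetyl-6-O-(tert-butyldimethylsilyl)-2-deoxy-4,5-O-isopropylidene-2-methylidene-7-oxoheptanoate, D-lyxo at C4–C6, both C3 epimers | COC(=O)C(=C)C(OC(C)=O)[C@H]1OC(C)(C)O[C@H]1[C@H](O[Si](C)(C)C(C)(C)C)C=O | intermediate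
11 | α-silyloxy acid: the 7-oic acid corresponding to 10 | COC(=O)C(=C)C(OC(C)=O)[C@H]1OC(C)(C)O[C@H]1[C@H](O[Si](C)(C)C(C)(C)C)C(=O)O | intermediate
12 | N-hydroxyphthalimide | O=C1c2ccccc2C(=O)N1O | starting material
13 | N-phthalimidoyl ester of 11 (radical precursor; single epimer at C5, both epimers at C2) | O=C(ON1C(=O)c2ccccc2C1=O)[C@@H](O[Si](C)(C)C(C)(C)C)[C@@H]1OC(C)(C)O[C@@H]1C(OC(C)=O)C(=C)C(=O)OC | intermediate
14 | ester enolate of the cyclised 2-acetoxy-5-silyloxy-3,4-isopropylidenedioxycyclohexanecarboxylate | COC([O-])=C1C[C@@H](O[Si](C)(C)C(C)(C)C)[C@@H]2OC(C)(C)O[C@@H]2C1OC(C)=O | intermediate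
15 | methyl 5-O-(tert-butyldimethylsilyl)-3,4-O-isopropylideneshikimate | COC(=O)C1=C[C@H]2OC(C)(C)O[C@H]2[C@H](O[Si](C)(C)C(C)(C)C)C1 | intermediate
16 | methyl shikimate | COC(=O)C1=C[C@@H](O)[C@@H](O)[C@H](O)C1 | intermediate
17 | methyl 3,4-O-(1-methoxyethylidene)shikimate (cyclic orthoacetate, both orthoester epimers) | COC(=O)C1=C[C@H]2OC(C)(OC)O[C@H]2[C@H](O)C1 | intermediate
18 | methyl 3-O-acetylshikimate | COC(=O)C1=C[C@@H](OC(C)=O)[C@@H](O)[C@H](O)C1 | intermediate
19 | (R)-2-methylbutanoic acid | CC[C@@H](C)C(=O)O | starting material
20 | methyl (3R,4S,5R)-3-acetoxy-4,5-bis{[(2R)-2-methylbutanoyl]oxy}cyclohex-1-ene-1-carboxylate | CC[C@@H](C)C(=O)O[C@@H]1[C@H](OC(C)=O)C=C(C(=O)OC)C[C@H]1OC(=O)[C@H](C)CC | target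

Total step count: 12. Longest linear sequence: 12 steps from 1 (fully linear; 6, 12 and 19 are purchased).

Steps most likely to fail

1. Step 9 (proposed new method). The C5 radical may be reduced or quenched by hydrogen-atom transfer before it closes. Phthalimide anion may displace the allylic acetate. Closure may also occur with the silyloxy group on the wrong face and give the C5 epimer. Fallback with known chemistry, setting out from 3 and returning at 15: H5IO6 in EtOAc would cleave the terminal acetonide of 3 to the α-silyloxy enal F1, and NaBH4 in MeOH would reduce it to the primary alcohol F2. Tf2O/pyridine at −40 °C would give the triflate F3, and the sodium salt of trimethyl phosphonoacetate (NaH, THF/DMF) would displace it to give the alkylated phosphonoacetate F4. Ozonolysis of the vinyl group (O3; PPh3) would give the phosphonate aldehyde F5, and an intramolecular Horner–Wadsworth–Emmons reaction (NaH, THF, 0 °C) would close C1=C2 and deliver 15. This polar closure keeps the mannose C4 configuration, which is that of natural C5, so it also removes the stereochemical uncertainty.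

2. Step 4. Addition to the hindered aldehyde may be slow, and during a long exposure to amine base the α-centre of the cis-dioxolane (C3) may epimerise. Fallback, setting out from 5 and returning at 7: vinylalumination. [α-(Methoxycarbonyl)vinyl]diisobutylaluminium, generated from methyl propiolate and i-Bu2AlH with N-methylmorpholine N-oxide in THF at 0 °C, would add 1,2 to the aldehyde and give 7 directly, without amine base and in a short reaction time. This fallback makes no new compound (F0).

3. Step 11. The orthoester may also engage O5, the hemiorthoester may open toward the 4-acetate, or the acetyl group may migrate from O3 to O4. Fallback, setting out from 16 and returning at 18: butane-2,3-dione, HC(OMe)3 and CSA in MeOH at reflux would protect the trans-diequatorial 4,5-diol selectively as the butane-2,3-diacetal F6. Ac2O/pyridine would acetylate the only free hydroxyl to give the diacetal 3-acetate F7, and TFA/H2O (9:1) would remove the diacetal to give 18.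

Further compounds
F1 | step 9 | 2-O-(tert-butyldimethylsilyl)-5,6-dideoxy-3,4-O-isopropylidene-D-arabino-hex-5-enose (α-silyloxy enal) | C=C[C@H]1OC(C)(C)O[C@H]1[C@H](O[Si](C)(C)C(C)(C)C)C=O
F2 | step 9 | primary alcohol from reduction of F1 | C=C[C@H]1OC(C)(C)O[C@H]1[C@H](O[Si](C)(C)C(C)(C)C)CO
F3 | step 9 | trifluoromethanesulfonate of F2 | C=C[C@H]1OC(C)(C)O[C@H]1[C@H](O[Si](C)(C)C(C)(C)C)COS(=O)(=O)C(F)(F)F
F4 | step 9 | alkylated trimethyl phosphonoacetate (both epimers at the phosphonate carbon) | C=C[C@H]1OC(C)(C)O[C@H]1[C@H](O[Si](C)(C)C(C)(C)C)CC(C(=O)OC)P(=O)(OC)OC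
F5 | step 9 | phosphonate aldehyde from ozonolysis of F4 | O=C[C@H]1OC(C)(C)O[C@H]1[C@H](O[Si](C)(C)C(C)(C)C)CC(C(=O)OC)P(=O)(OC)OC
F0 | step 4 | none | none
F6 | step 11 | methyl 4,5-O-[(2S,3S)-2,3-dimethoxybutane-2,3-diyl]shikimate | COC(=O)C1=C[C@@H](O)[C@H]2O[C@](C)(OC)[C@@](C)(OC)O[C@@H]2C1
F7 | step 11 | methyl 3-O-acetyl-4,5-O-[(2S,3S)-2,3-dimethoxybutane-2,3-diyl]shikimate | COC(=O)C1=C[C@@H](OC(C)=O)[C@H]2O[C@](C)(OC)[C@@](C)(OC)O[C@@H]2C1
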